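Compare the two charges first: the flask holds twice the substrate of the north run, at the same gas.

- north: substrate 0.55 M; gas phase 190 mM (held); run made earlier
- flask: substrate 1.1 M; gas phase 190 mM (held); time 20 min

north run (percent of the substrate charged)

| time / s | target / % | substrate / % |
|---|---|---|
| 10.0 | 0 | 74.7 |
| 25.0 | 6.1 | 57.7 |
| 40.0 | 7.7 | 46.1 |
| 60.0 | 10.9 | 41.1 |
| 90.0 | 13.3 | 34.6 |
| 120 | 18.6 | 28.2 |

(scatter of a reading: 1 percentage point)

1. how much target there is at 20 min, in percent of the substrate charged
2. the change that raises the amount of target at 20 min, in percent of the substrate charged most ("none" if none brings more than 2 percentage points) (Friday's / Monday's / none)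
3. amount of target at 20 min, in percent of the substrate charged, after Monday's

- Friday's: doubling the saturation concentration of gas phase, all else as stated
- Monday's: doubling the transfer coefficient of the gas phase, all else as stated

- a species is counted by the substrate in it: one self-condensation product counts as two
- at the start none of the gas is dissolved
- what was read earlier has a scatter of 1 percentage point, one standard deviation
- reactions considered so far: gas phase <-> dissolved gas; substrate + dissolved gas -> target; dissolved gas + target -> over-reacted product; substrate <-> dormant form; 2 substrate -> self-condensation product

So the question is what concentration does. Substrate reaches target by a step with one substrate in it, but self-condensation product by a step with two. Both run on the same clock, so I divide one rate by the other and time drops out.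

From 25.0 s to 120 s the north run gains 13 percentage points of target and loses 30 points of substrate. So 1.36 go elsewhere for each one that becomes target, at a mean substrate of 0.236 M. That gives 5.76 M⁻¹, the waste ratio: substrate lost elsewhere per substrate made into target, per molar of substrate, a selectivity factor. It is a reading, with scatter in it and dormant form unseparated, and it assumes steady dissolved gas.

The north run has lost 71.8 % of its substrate by 120 s, and the flask runs ten times as long, so I sum down to an empty flask. With x the waste ratio times the charge, here 6.33, the share passing through target is ln(1+x)/x, which is 31.5 %. That share holds target and over-reacted product together, so I expect less target than that. Friday's divides the ratio by 2 if dissolved gas follows saturation, giving 45.1 %, more than now. But that share again holds over-reacted product, and dissolved gas stands in the over-reaction step too, so it doesn't show whether target itself gains over 2 points. I lean to Friday's, as a guess at the direction and not as a reckoned gain.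

The forecast differs from my reckoning: it gives 55 %, none as the best change and 35 % after Monday's, reading that “the reaction is gas-transfer limited”. The flask gives 23.7 % of target, and Friday's is the best change.

    gas phase ⇌ dissolved gas, rate k1*(csat - [dissolved gas]) (kL = 0.210 s⁻¹)
    substrate + dissolved gas → target (k = 0.0180 M⁻¹ s⁻¹)
    dissolved gas + target → over-reacted product (k = 0.00120 M⁻¹ s⁻¹)
    substrate ⇌ dormant form (K = 0.390, k = 0.0170 s⁻¹)
    2 substrate → self-condensation product (k = 0.0130 M⁻¹ s⁻¹)

Beside the 23.7 % of target, the flask holds 5.75 % of over-reacted product at 20.0 min, together 29.5 % against my 31.5 %. Friday's gains 2.9 points and Monday's 0.54 points, which makes 24.3 %. The neighbour flask charged with 1.9 M has x of 10.9, so the same reckoning gives 22.7 %. That neighbour flask holds 16.7 % of target and 4.13 % of over-reacted product, together 20.8 %.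

The data are calculated with made-up constants.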